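**Plan**
- Retrosynthesis: the aryl ketone is taken back to a benzylic carbinol and the C5 methylene to a menthyl acetal carbon. The C–C bonds cut are C3–C(carbinol) (aldol) and C4–CH2Ar (conjugate addition, the CH2 masked as a dithiane carbon).
- Enabling feature: the γ-butyrolactone ring carries an aroyl group on C3 (α to the lactone C=O) and an arylmethyl group on C4 (β), trans to each other. This is the pattern left by a nucleophile at C4 and an electrophile at C3 of a furan-2(5H)-one.
- Forward order: the five-membered ring is already present in the butenolide made from furfural. Dithiane anion, butenolide and aldehyde are joined in one flask. The ring is opened and reclosed once, when the acetal carbon is reduced to C5H2.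
- Stereochemistry: (−)-menthol and a crystallisation fix C5 of the butenolide as R. That centre sends the carbanion to the opposite face at C4, and the new C4 group sends the aldehyde to the opposite face at C3. C5 is then erased.
- End game: desulfurisation, reductive removal of menthol with relactonisation, oxidation of the carbinol, debenzylation.

Key step: step 4

Assumption: the carbinol carbon formed in step 4 is carried as a mixture of epimers through 13, 14 and 17, because step 7 turns it into the carbonyl carbon. "Menthyloxy" below means [(1R,2S,5R)-5-methyl-2-(propan-2-yl)cyclohexyl]oxy.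

**Route**

Step 1
Reactants: 1 furfural
Product: 3 5-hydroxyfuran-2(5H)-one (racemic), via furfural endoperoxide 2 (not isolated)
Conditions: O2, rose bengal (cat.), MeOH, hν (visible), 20 °C
Reagents that add atoms: oxygen, O=O
Why: Singlet oxygen adds across the furan diene in a [4+2] cycloaddition, and methanolysis of the formyl group of endoperoxide 2 triggers a Grob-type fragmentation that expels methyl formate and leaves the γ-hydroxybutenolide (dye-sensitised photo-oxygenation of a furan).

Step 2
Reactants: 3 5-hydroxyfuran-2(5H)-one; 4 (−)-menthol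
Product: 6 (5R)-5-{[(1R,2S,5R)-5-methyl-2-(propan-2-yl)cyclohexyl]oxy}furan-2(5H)-one, via 5S acetal epimer 5 (not isolated)
Conditions: camphorsulfonic acid (cat.), toluene, reflux (Dean–Stark); crystallise from petroleum ether, −20 °C; mother liquor re-equilibrated with the acid and recrystallised
Reagents that add atoms: none
Why: Acid-catalysed acetalisation through the cyclic acyloxocarbenium ion gives both C5 epimers, of which the (5R) one should crystallise while the acid re-equilibrates the (5S) epimer 5 left in solution, so C5 is set by crystallisation-driven separation of diastereomers against the fixed centres of menthol.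

Step 3
Reactants: 7 veratraldehyde
Product: 8 2-(3,4-dimethoxyphenyl)-1,3-dithiane
Conditions: HS(CH2)3SH, BF3·OEt2 (cat.), CH2Cl2, 0 °C → rt
Reagents that add atoms: 1,3-propanedithiol, SCCCS
Why: Lewis-acid-catalysed dithioacetalisation of an aromatic aldehyde turns the formyl carbon into an acidic acyl-anion equivalent that can later be reduced to CH2.

Step 4
Reactants: 8 2-(3,4-dimethoxyphenyl)-1,3-dithiane; 6 (5R)-5-(menthyloxy)furan-2(5H)-one; 9 4-(benzyloxy)-3-methoxybenzaldehyde
Product: 13 (3S,4R,5R)-3-{[4-(benzyloxy)-3-methoxyphenyl](hydroxy)methyl}-4-[2-(3,4-dimethoxyphenyl)-1,3-dithian-2-yl]-5-(menthyloxy)oxolan-2-one (both carbinol epimers), via lithiated dithiane 10 (not isolated), via lithium enolate 11 (not isolated), via lithium aldolate 12 (not isolated)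
Conditions: n-BuLi, THF, −78 → −20 °C; then 6, −78 °C; then 9, −78 °C; AcOH quench at −78 °C
Reagents that add atoms: none
Why: n-BuLi removes the C2–H of dithiane 8 to give the sulfur- and aryl-stabilised carbanion 10, which adds in a Michael sense to C4 of butenolide 6; the lactone enolate 11 then attacks the non-enolisable aldehyde 9 through C3, and aldolate 12 is protonated cold before retro-aldol cleavage can set in. The closest known reaction type is the three-component tandem conjugate addition–aldol of lithiated aryl dithioacetals, butenolides and aromatic aldehydes used for lignan lactones. No ring is closed; the two new bonds are C4–C(dithiane) and C3–C(carbinol). The new C4 centre is controlled by the (5R) acetal centre, whose menthyloxy group shields one face so that 10 enters anti to it (4,5-trans), and the new C3 centre is controlled by the bulky C4 substituent just installed, which sends the aldehyde to the opposite face (3,4-trans); the carbinol carbon is not controlled and need not be. The step needs 1,4- over 1,2-addition and C- over O-trapping of the enolate: the soft, delocalised dithiane anion secures the first and the aldehyde electrophile at low temperature secures the second.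

Step 5
Reactants: 13 tandem adduct
Product: 14 (3S,4R,5R)-3-{[4-(benzyloxy)-3-methoxyphenyl](hydroxy)methyl}-4-(3,4-dimethoxybenzyl)-5-(menthyloxy)oxolan-2-one (carbinol epimers)
Conditions: NiCl2·6H2O, NaBH4, MeOH/THF, 0 °C
Reagents that add atoms: none
Why: Nickel boride formed in the flask cleaves both benzylic C–S bonds (reductive desulfurisation of a dithioacetal) under conditions that should leave the aryl benzyl ether, the benzylic alcohol and the three ring stereocentres untouched, so the dithiane carbon becomes the benzylic CH2.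

Step 6
Reactants: 14 desulfurised acetal lactone
Product: 17 (3S,4R)-3-{[4-(benzyloxy)-3-methoxyphenyl](hydroxy)methyl}-4-(3,4-dimethoxybenzyl)oxolan-2-one (carbinol epimers), via potassium formyl carboxylate 15 (not isolated), via potassium dihydroxy carboxylate 16 (not isolated)
Conditions: NaBH4, KOH, MeOH/H2O, 0 °C → rt; then 1 M HCl to pH 2–3, rt
Reagents that add atoms: potassium hydroxide, [K+].[OH-] (its oxygen enters the carboxyl group on ring opening, and either carboxyl oxygen can remain as the lactone C=O after reclosure)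
Why: Hydroxide opens the acyl acetal (saponification of a pseudo-ester), the menthyl hemiacetal collapses to aldehyde 15, which the borohydride already present reduces before C4 can epimerise, and acidification of 16 closes the γ-lactone onto the new primary alcohol, so the former acetal carbon ends as C5H2 while the carboxylate stage blocks retro-aldol cleavage.

Step 7
Reactants: 17 hydroxy lactone
Product: 18 (3S,4R)-3-[4-(benzyloxy)-3-methoxybenzoyl]-4-(3,4-dimethoxybenzyl)oxolan-2-one
Conditions: Dess–Martin periodinane, CH2Cl2, 0 °C → rt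
Reagents that add atoms: none
Why: Dess–Martin oxidation of a secondary benzylic β-hydroxy lactone to the β-keto lactone under neutral conditions merges both carbinol epimers into one compound, and the now enolisable C3 should keep the 3,4-trans arrangement because that is the thermodynamically preferred one.

Step 8
Reactants: 18 benzyl-protected keto lactone
Product: 19 (3S,4R)-4-(3,4-dimethoxybenzyl)-3-(4-hydroxy-3-methoxybenzoyl)oxolan-2-one (target)
Conditions: H2 (1 atm), 10% Pd/C, EtOAc, rt
Reagents that add atoms: none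
Why: Hydrogenolysis of an aryl benzyl ether over Pd/C at 1 atm is much faster than reduction of the electron-rich aryl ketone, so stopping after one equivalent of H2 should free the phenol without touching the keto lactone.

**Compound list**
1 | furfural (furan-2-carbaldehyde) | O=Cc1ccco1 | starting material
2 | furfural endoperoxide, 2,3,7-trioxabicyclo[2.2.1]hept-5-ene-1-carbaldehyde (racemic) | O=CC12OOC(O1)C=C2 | intermediate
3 | 5-hydroxyfuran-2(5H)-one (racemic) | O=C1OC(O)C=C1 | intermediate
4 | (−)-menthol, (1R,2S,5R)-5-methyl-2-(propan-2-yl)cyclohexan-1-ol | CC(C)[C@@H]1CC[C@@H](C)C[C@H]1O | starting material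
5 | (5S)-5-{[(1R,2S,5R)-5-methyl-2-(propan-2-yl)cyclohexyl]oxy}furan-2(5H)-one | O=C1O[C@H](O[C@@H]2C[C@H](C)CC[C@H]2C(C)C)C=C1 | intermediate
6 | (5R)-5-{[(1R,2S,5R)-5-methyl-2-(propan-2-yl)cyclohexyl]oxy}furan-2(5H)-one | O=C1O[C@@H](O[C@@H]2C[C@H](C)CC[C@H]2C(C)C)C=C1 | intermediate
7 | veratraldehyde (3,4-dimethoxybenzaldehyde) | COc1ccc(C=O)cc1OC | starting material
8 | 2-(3,4-dimethoxyphenyl)-1,3-dithiane | COc1ccc(C2SCCCS2)cc1OC | intermediate
9 | 4-(benzyloxy)-3-methoxybenzaldehyde | COc1cc(C=O)ccc1OCc1ccccc1 | starting material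
10 | 2-lithio-2-(3,4-dimethoxyphenyl)-1,3-dithiane | [Li]C1(c2ccc(OC)c(OC)c2)SCCCS1 | intermediate
11 | lithium enolate of (4R,5R)-4-[2-(3,4-dimethoxyphenyl)-1,3-dithian-2-yl]-5-(menthyloxy)oxolan-2-one | [Li]OC1=C[C@@H](C2(c3ccc(OC)c(OC)c3)SCCCS2)[C@H](O[C@@H]2C[C@H](C)CC[C@H]2C(C)C)O1 | intermediate
12 | lithium alkoxide of adduct 13 (carbinol epimers) | COc1cc(C(O[Li])[C@H]2C(=O)O[C@@H](O[C@@H]3C[C@H](C)CC[C@H]3C(C)C)[C@@H]2C2(c3ccc(OC)c(OC)c3)SCCCS2)ccc1OCc1ccccc1 | intermediate
13 | (3S,4R,5R)-3-{[4-(benzyloxy)-3-methoxyphenyl](hydroxy)methyl}-4-[2-(3,4-dimethoxyphenyl)-1,3-dithian-2-yl]-5-(menthyloxy)oxolan-2-one (carbinol epimers) | COc1cc(C(O)[C@H]2C(=O)O[C@@H](O[C@@H]3C[C@H](C)CC[C@H]3C(C)C)[C@@H]2C2(c3ccc(OC)c(OC)c3)SCCCS2)ccc1OCc1ccccc1 | intermediate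
14 | (3S,4R,5R)-3-{[4-(benzyloxy)-3-methoxyphenyl](hydroxy)methyl}-4-(3,4-dimethoxybenzyl)-5-(menthyloxy)oxolan-2-one (carbinol epimers) | COc1cc(C(O)[C@H]2C(=O)O[C@@H](O[C@@H]3C[C@H](C)CC[C@H]3C(C)C)[C@@H]2Cc2ccc(OC)c(OC)c2)ccc1OCc1ccccc1 | intermediate
15 | potassium (2S,3R)-2-{[4-(benzyloxy)-3-methoxyphenyl](hydroxy)methyl}-3-(3,4-dimethoxybenzyl)-4-oxobutanoate (carbinol epimers) | COc1cc(C(O)[C@@H](C(=O)[O-])[C@H](C=O)Cc2ccc(OC)c(OC)c2)ccc1OCc1ccccc1.[K+] | intermediate
16 | potassium (2S,3R)-2-{[4-(benzyloxy)-3-methoxyphenyl](hydroxy)methyl}-3-(3,4-dimethoxybenzyl)-4-hydroxybutanoate (carbinol epimers) | COc1cc(C(O)[C@@H](C(=O)[O-])[C@H](CO)Cc2ccc(OC)c(OC)c2)ccc1OCc1ccccc1.[K+] | intermediate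
17 | (3S,4R)-3-{[4-(benzyloxy)-3-methoxyphenyl](hydroxy)methyl}-4-(3,4-dimethoxybenzyl)oxolan-2-one (carbinol epimers) | COc1cc(C(O)[C@H]2C(=O)OC[C@@H]2Cc2ccc(OC)c(OC)c2)ccc1OCc1ccccc1 | intermediate
18 | (3S,4R)-3-[4-(benzyloxy)-3-methoxybenzoyl]-4-(3,4-dimethoxybenzyl)oxolan-2-one | COc1cc(C(=O)[C@H]2C(=O)OC[C@@H]2Cc2ccc(OC)c(OC)c2)ccc1OCc1ccccc1 | intermediate
19 | (3S,4R)-4-(3,4-dimethoxybenzyl)-3-(4-hydroxy-3-methoxybenzoyl)oxolan-2-one | COc1cc(C(=O)[C@H]2C(=O)OC[C@@H]2Cc2ccc(OC)c(OC)c2)ccc1O | target

**Count**
Total steps: 8. Longest linear sequence: 7 steps (1 → 3 → 6 → 13 → 14 → 17 → 18 → 19); the dithiane branch adds one step and joins at step 4.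

**Steps most likely to fail**

Step 4. The aldolate may revert by retro-aldol before the quench, the carbanion may abstract the acetal C5–H instead of adding, or the conjugate addition and the aldol may demand incompatible temperatures, giving incomplete trapping or eroded 3,4-trans selectivity. Fallback: the tandem is split into two operations. Setting out from 8 and 6, only the conjugate addition is run (n-BuLi, THF, −78 °C, then 6, NH4Cl quench), which passes through 10 and 11 and gives after protonation the 3-unsubstituted lactone (4R,5R)-4-[2-(3,4-dimethoxyphenyl)-1,3-dithian-2-yl]-5-(menthyloxy)oxolan-2-one F1. This can be purified and its 4,5-trans configuration secured. Enolate 11 is then regenerated from F1 with LiN(SiMe3)2 in THF at −78 °C and treated with 9 under its own optimal conditions; a cold AcOH quench leads through 12 back to 13.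

Step 6. The carbinol alkoxide may trigger retro-aldol cleavage before the lactone is opened, C4 may epimerise through the transient aldehyde, and the electron-rich benzylic carbinol may ionise on acidification (dehydration or Friedel–Crafts closure onto the dimethoxybenzyl ring). Fallback: the carbinol is masked before the ring is opened. Setting out from 14, TBSOTf and 2,6-lutidine in CH2Cl2 (−78 → 0 °C) should give the silyl ether (3S,4R,5R)-3-{[4-(benzyloxy)-3-methoxyphenyl][(tert-butyldimethylsilyl)oxy]methyl}-4-(3,4-dimethoxybenzyl)-5-(menthyloxy)oxolan-2-one F3. The same NaBH4/KOH treatment then passes through the potassium silyloxy formyl carboxylate F4 and the potassium silyloxy hydroxy carboxylate F5 (neither isolated), and acidification closes the silyloxy lactone (3S,4R)-3-{[4-(benzyloxy)-3-methoxyphenyl][(tert-butyldimethylsilyl)oxy]methyl}-4-(3,4-dimethoxybenzyl)oxolan-2-one F6. HF·pyridine in THF removes the silyl group and the route is rejoined at 17.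

Step 5. The benzyl ether may be lost on the nickel surface, borohydride may begin to attack the acyl acetal, or the second C–S bond at the hindered centre may resist cleavage. Fallback: the nickel hydrogenolysis is replaced by a homogeneous radical-chain reduction. Setting out from 13, excess Bu3SnH with AIBN in toluene at reflux cleaves the first C–S bond to the ring-opened monosulfide 3-{[4-(benzyloxy)-3-methoxyphenyl](hydroxy)methyl}-4-[(3,4-dimethoxyphenyl)({3-[(tributylstannyl)sulfanyl]propyl}sulfanyl)methyl]-5-(menthyloxy)oxolan-2-one F2 (not isolated). The benzylic C–S bond of F2 is then cleaved in the same way, and the route is rejoined at 14. No hydride nucleophile and no metal surface are present, so the aryl benzyl ether, the carbinol and the acyl acetal should survive.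

**Further compounds**
F1 | step 4 | (4R,5R)-4-[2-(3,4-dimethoxyphenyl)-1,3-dithian-2-yl]-5-(menthyloxy)oxolan-2-one | O=C1C[C@@H](C2(c3ccc(OC)c(OC)c3)SCCCS2)[C@H](O[C@@H]2C[C@H](C)CC[C@H]2C(C)C)O1
F2 | step 5 | 3-{[4-(benzyloxy)-3-methoxyphenyl](hydroxy)methyl}-4-[(3,4-dimethoxyphenyl)({3-[(tributylstannyl)sulfanyl]propyl}sulfanyl)methyl]-5-(menthyloxy)oxolan-2-one | COc1cc(C(O)[C@H]2C(=O)O[C@@H](O[C@@H]3C[C@H](C)CC[C@H]3C(C)C)[C@@H]2C(SCCCS[Sn](CCCC)(CCCC)CCCC)c2ccc(OC)c(OC)c2)ccc1OCc1ccccc1
F3 | step 6 | (3S,4R,5R)-3-{[4-(benzyloxy)-3-methoxyphenyl][(tert-butyldimethylsilyl)oxy]methyl}-4-(3,4-dimethoxybenzyl)-5-(menthyloxy)oxolan-2-one | COc1cc(C(O[Si](C)(C)C(C)(C)C)[C@H]2C(=O)O[C@@H](O[C@@H]3C[C@H](C)CC[C@H]3C(C)C)[C@@H]2Cc2ccc(OC)c(OC)c2)ccc1OCc1ccccc1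
F4 | step 6 | potassium (2S,3R)-2-{[4-(benzyloxy)-3-methoxyphenyl][(tert-butyldimethylsilyl)oxy]methyl}-3-(3,4-dimethoxybenzyl)-4-oxobutanoate | COc1cc(C(O[Si](C)(C)C(C)(C)C)[C@@H](C(=O)[O-])[C@H](C=O)Cc2ccc(OC)c(OC)c2)ccc1OCc1ccccc1.[K+]
F5 | step 6 | potassium (2S,3R)-2-{[4-(benzyloxy)-3-methoxyphenyl][(tert-butyldimethylsilyl)oxy]methyl}-3-(3,4-dimethoxybenzyl)-4-hydroxybutanoate | COc1cc(C(O[Si](C)(C)C(C)(C)C)[C@@H](C(=O)[O-])[C@H](CO)Cc2ccc(OC)c(OC)c2)ccc1OCc1ccccc1.[K+]
F6 | step 6 | (3S,4R)-3-{[4-(benzyloxy)-3-methoxyphenyl][(tert-butyldimethylsilyl)oxy]methyl}-4-(3,4-dimethoxybenzyl)oxolan-2-one | COc1cc(C(O[Si](C)(C)C(C)(C)C)[C@H]2C(=O)OC[C@@H]2Cc2ccc(OC)c(OC)c2)ccc1OCc1ccccc1
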